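**Plan**
- Retrosynthesis: first cut the enone C=C on the ether-bearing aryl side of the diarylheptanoid (aldol condensation of an aryl aldehyde with feruloylacetone). Then open the cyclohexene at two bonds, CH2–CH(side chain) and C(methyl)–CH(OAr).
- Enabling feature: the ring carbinol carbon lies between the side-chain methine and the vinylic CH. At the ketone level these carbons plus the methyl-bearing carbon form a 2-silyloxy-1,3-diene (citronellal C2 and C1 plus a propenyl unit). The ring CH2–CH(OAr) pair is the alkene of a 2-aryloxyacrolein, and the 1,4 relation of the two oxygenated ring carbons matches the innate "para" regiochemistry; the formyl group is a helper that is removed later.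
- Forward: (S)-citronellal gives the silyloxy diene and vanillonitrile gives the 2-aryloxyacrolein. A catalytic asymmetric Diels–Alder reaction closes the only new ring, followed by decarbonylation, enol ether to enone, 1,2-reduction and nitrile to aldehyde. The heptanoid chain is joined last.
- Stereochemistry: the side-chain centre comes from (S)-citronellal. The aryloxy carbon and the ring methine come from the catalyst-controlled, formyl-endo cycloaddition, carried through a stereoretentive decarbonylation. The carbinol comes from axial hydride delivery to the enone, and the E alkenes from thermodynamically controlled condensations.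

Key step: step 6

Assumption: the oxazaborolidinium catalyst is taken to shield one face of the bound enal of the dienophile, as for other 2-substituted acroleins; one calibration run settles the choice of catalyst enantiomer.

Step 1
Reactants: 1 (S)-citronellal; 2 allylmagnesium bromide
Product: 3 (6S)-6,10-dimethylundeca-1,9-dien-4-ol (both C4 epimers)
Conditions: Et2O, −78 to 0 °C; then H2O
Reagents that add atoms: none
Why: Grignard 1,2-addition joins the future carbinol carbon to a three-carbon unit; the new carbinol centre is left uncontrolled because the next step oxidises it.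

Step 2
Reactants: 3 (6S)-6,10-dimethylundeca-1,9-dien-4-ol
Product: 5 (2E,6S)-6,10-dimethylundeca-2,9-dien-4-one, via allyl ketone 4 (not isolated)
Conditions: Dess–Martin periodinane, CH2Cl2, 0 °C to rt; aqueous NaHCO3 wash; then DBU (0.1 equiv), CH2Cl2, rt
Reagents that add atoms: none
Why: Dess–Martin oxidation and base-mediated conjugation of the β,γ-enone should give the thermodynamically favoured (E)-enone, and the C6 centre is β to the carbonyl and cannot enolise.

Step 3
Reactants: 5 (2E,6S)-6,10-dimethylundeca-2,9-dien-4-one
Product: 6 triisopropyl{[(2E,4Z,6S)-6,10-dimethylundeca-2,4,9-trien-4-yl]oxy}silane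
Conditions: TIPSOTf, Et3N, CH2Cl2, 0 °C
Reagents that add atoms: triisopropylsilyl trifluoromethanesulfonate, CC(C)[Si](C(C)C)(C(C)C)OS(=O)(=O)C(F)(F)F
Why: Soft enolisation (silyl triflate and amine) at the α′-CH2 should give the cross-conjugated 2-silyloxy diene as the Z enol ether, which places the side chain on the outside of the s-cis diene.

Step 4
Reactants: 7 4-hydroxy-3-methoxybenzonitrile; 8 2-bromo-1,1-diethoxyethane
Product: 9 4-(2,2-diethoxyethoxy)-3-methoxybenzonitrile
Conditions: K2CO3, DMF, 110 °C
Reagents that add atoms: none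
Why: Williamson O-alkylation of the acidic cyanophenol with a primary bromide, the acetal masking the aldehyde.

Step 5
Reactants: 9 4-(2,2-diethoxyethoxy)-3-methoxybenzonitrile
Product: 11 2-(4-cyano-2-methoxyphenoxy)acrolein, via aryloxyacetaldehyde 10 (not isolated)
Conditions: TsOH·H2O (0.1 equiv), THF–H2O, 50 °C; then 37 % aq. CH2O, pyrrolidine (0.2 equiv), propionic acid (0.1 equiv), 45 °C
Reagents that add atoms: water, O; formaldehyde, C=O
Why: Acetal hydrolysis followed by amine-catalysed Mannich condensation and elimination (α-methylenation of an aldehyde with one enolisable position) should give the captodative acrolein, which is used at once.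

Step 6
Reactants: 6 triisopropyl{[(2E,4Z,6S)-6,10-dimethylundeca-2,4,9-trien-4-yl]oxy}silane; 11 2-(4-cyano-2-methoxyphenoxy)acrolein
Product: 12 4-{[(1S,2S,5R)-1-formyl-2-methyl-5-[(2S)-6-methylhept-5-en-2-yl]-4-[(triisopropylsilyl)oxy]cyclohex-3-en-1-yl]oxy}-3-methoxybenzonitrile (formyl, ring methyl and side chain mutually cis; aryloxy trans to them)
Conditions: 1-(2-methylphenyl)-3,3-diphenyltetrahydro-1H,3H-pyrrolo[1,2-c][1,3,2]oxazaborole (0.2 equiv, of the handedness that delivers (1S,2S,5R)-12), (CF3SO2)2NH (0.2 equiv), CH2Cl2, −78 to −40 °C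
Reagents that add atoms: none
Why: Concerted but asynchronous normal-demand [4+2] cycloaddition: the oxazaborolidinium ion binds the formyl oxygen of s-trans 11, and the silyloxy-activated diene attacks through its side-chain-bearing terminus at the unsubstituted CH2 of the enal before the methyl-bearing terminus closes onto the aryloxy carbon. The closest known reaction type is the cationic-oxazaborolidine-catalysed Diels–Alder reaction of 2-(trialkylsilyloxy)-1,3-dienes with 2-substituted acroleins. The only ring formed is the cyclohexene, closed by an intermolecular six-centre suprafacial cycloaddition that makes the CH2–CH(side chain) and C(methyl)–C(OAr) bonds together. The quaternary aryloxy carbon is set by the catalyst, which shields one face of the bound enal; the side-chain methine and the transient CH–CH3 centre follow from the formyl-endo transition state and the (2E,4Z) geometry, which puts both diene end groups outside so that both end up cis to the formyl group and trans to the aryloxy group, independently of the remote citronellal centre. The step needs "para" regiochemistry, formyl-endo selectivity and reaction at the diene in preference to the isolated trisubstituted alkene or to hetero-Diels–Alder and open-chain Mukaiyama–Michael pathways; these are secured by the 2-silyloxy group (largest HOMO coefficient at the side-chain terminus), by Lewis-acid activation of a carbonyl dienophile on an acyclic diene, and by the electron-rich s-cis-accessible diene at low temperature.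

Step 7
Reactants: 12 formyl cycloadduct
Product: 13 4-{[(1S,2S,5R)-2-methyl-5-[(2S)-6-methylhept-5-en-2-yl]-4-[(triisopropylsilyl)oxy]cyclohex-3-en-1-yl]oxy}-3-methoxybenzonitrile
Conditions: RhCl(PPh3)3 (1.1 equiv), toluene, 110 °C
Reagents that add atoms: none
Why: Tsuji–Wilkinson decarbonylation (oxidative addition of the formyl C–H to monovalent rhodium, CO extrusion, C–H reductive elimination) should replace CHO by H with retention, leaving the aryloxy group trans to the side chain.

Step 8
Reactants: 13 silyl enol ether
Product: 14 4-{[(1S,5R)-2-methyl-5-[(2S)-6-methylhept-5-en-2-yl]-4-oxocyclohex-2-en-1-yl]oxy}-3-methoxybenzonitrile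
Conditions: Pd(OAc)2 (1.2 equiv), MeCN, 40 °C
Reagents that add atoms: none
Why: Saegusa–Ito oxidation: the palladium enolate can only eliminate the hydrogen of the CH–CH3 carbon, which places the alkene next to the ring methyl and erases that transient stereocentre.

Step 9
Reactants: 14 enone
Product: 15 4-{[(1S,4R,5R)-4-hydroxy-2-methyl-5-[(2S)-6-methylhept-5-en-2-yl]cyclohex-2-en-1-yl]oxy}-3-methoxybenzonitrile
Conditions: NaBH4, CeCl3·7H2O, MeOH, −78 °C
Reagents that add atoms: none
Why: Luche 1,2-reduction: in the half-chair with the side chain pseudo-equatorial and the aryloxy group pseudo-axial (avoiding allylic strain with the ring methyl), axial hydride delivery should give the pseudo-equatorial alcohol, trans to the side chain and cis to the aryl ether.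

Step 10
Reactants: 15 allylic alcohol nitrile
Product: 16 4-{[(1S,4R,5R)-4-hydroxy-2-methyl-5-[(2S)-6-methylhept-5-en-2-yl]cyclohex-2-en-1-yl]oxy}-3-methoxybenzaldehyde
Conditions: i-Bu2AlH (3 equiv), CH2Cl2, −78 °C; then aq. KNaC4H4O6
Reagents that add atoms: water, O
Why: Hydride reduction of the aryl nitrile stops at the N-aluminoimine (the free alcohol is first converted to its aluminium alkoxide), which hydrolyses to the aldehyde on work-up.

Step 11
Reactants: 17 vanillin; 18 pentane-2,4-dione (3 equiv)
Product: 19 feruloylacetone, (1E,4Z)-5-hydroxy-1-(4-hydroxy-3-methoxyphenyl)hexa-1,4-dien-3-one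
Conditions: B2O3, B(OBu)3, n-BuNH2 (0.2 equiv), EtOAc, 75 °C; then 0.4 M HCl, 60 °C
Reagents that add atoms: none
Why: Boron complexation of the diketone blocks Knoevenagel reaction at the central carbon, so a terminal methyl undergoes aldol condensation to the E alkene, and the excess diketone limits double condensation.

Step 12
Reactants: 16 aryl aldehyde; 19 feruloylacetone
Product: 20 terpecurcumin B, (1E,4Z,6E)-5-hydroxy-1-(4-hydroxy-3-methoxyphenyl)-7-(4-{[(1S,4R,5R)-4-hydroxy-2-methyl-5-[(2S)-6-methylhept-5-en-2-yl]cyclohex-2-en-1-yl]oxy}-3-methoxyphenyl)hepta-1,4,6-trien-3-one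
Conditions: B2O3, B(OBu)3, n-BuNH2 (0.3 equiv), EtOAc, 70 °C; then dilute aq. AcOH, rt
Reagents that add atoms: none
Why: Boron-templated aldol condensation of the remaining methyl group of 19 with the aldehyde should give the E alkene, and mild acidic hydrolysis frees the enolised diketone without ionising the allylic alcohol or ether.

**Compound list**
1 | (S)-citronellal, (3S)-3,7-dimethyloct-6-enal | O=CC[C@@H](C)CCC=C(C)C | starting material
2 | allylmagnesium bromide | C=CC[Mg]Br | starting material
3 | (6S)-6,10-dimethylundeca-1,9-dien-4-ol (C4 epimers) | C=CCC(O)C[C@@H](C)CCC=C(C)C | intermediate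
4 | (6S)-6,10-dimethylundeca-1,9-dien-4-one (allyl ketone, formed in the flask) | C=CCC(=O)C[C@@H](C)CCC=C(C)C | intermediate
5 | (2E,6S)-6,10-dimethylundeca-2,9-dien-4-one | C/C=C/C(=O)C[C@@H](C)CCC=C(C)C | intermediate
6 | triisopropyl{[(2E,4Z,6S)-6,10-dimethylundeca-2,4,9-trien-4-yl]oxy}silane | C/C=C/C(O[Si](C(C)C)(C(C)C)C(C)C)=C/[C@@H](C)CCC=C(C)C | intermediate
7 | 4-hydroxy-3-methoxybenzonitrile | N#Cc1ccc(O)c(OC)c1 | starting material
8 | 2-bromo-1,1-diethoxyethane | CCOC(CBr)OCC | starting material
9 | 4-(2,2-diethoxyethoxy)-3-methoxybenzonitrile | CCOC(COc1ccc(C#N)cc1OC)OCC | intermediate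
10 | 3-methoxy-4-(2-oxoethoxy)benzonitrile (aryloxyacetaldehyde, formed in the flask) | O=CCOc1ccc(C#N)cc1OC | intermediate
11 | 2-(4-cyano-2-methoxyphenoxy)acrolein | C=C(C=O)Oc1ccc(C#N)cc1OC | intermediate
12 | 4-{[(1S,2S,5R)-1-formyl-2-methyl-5-[(2S)-6-methylhept-5-en-2-yl]-4-[(triisopropylsilyl)oxy]cyclohex-3-en-1-yl]oxy}-3-methoxybenzonitrile | N#Cc1ccc(O[C@@]2(C=O)C[C@H]([C@@H](C)CCC=C(C)C)C(O[Si](C(C)C)(C(C)C)C(C)C)=C[C@@H]2C)c(OC)c1 | intermediate
13 | 4-{[(1S,2S,5R)-2-methyl-5-[(2S)-6-methylhept-5-en-2-yl]-4-[(triisopropylsilyl)oxy]cyclohex-3-en-1-yl]oxy}-3-methoxybenzonitrile | N#Cc1ccc(O[C@H]2C[C@H]([C@@H](C)CCC=C(C)C)C(O[Si](C(C)C)(C(C)C)C(C)C)=C[C@@H]2C)c(OC)c1 | intermediate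
14 | 4-{[(1S,5R)-2-methyl-5-[(2S)-6-methylhept-5-en-2-yl]-4-oxocyclohex-2-en-1-yl]oxy}-3-methoxybenzonitrile | N#Cc1ccc(O[C@H]2C[C@H]([C@@H](C)CCC=C(C)C)C(=O)C=C2C)c(OC)c1 | intermediate
15 | 4-{[(1S,4R,5R)-4-hydroxy-2-methyl-5-[(2S)-6-methylhept-5-en-2-yl]cyclohex-2-en-1-yl]oxy}-3-methoxybenzonitrile | N#Cc1ccc(O[C@H]2C[C@H]([C@@H](C)CCC=C(C)C)[C@@H](O)C=C2C)c(OC)c1 | intermediate
16 | 4-{[(1S,4R,5R)-4-hydroxy-2-methyl-5-[(2S)-6-methylhept-5-en-2-yl]cyclohex-2-en-1-yl]oxy}-3-methoxybenzaldehyde | O=Cc1ccc(O[C@H]2C[C@H]([C@@H](C)CCC=C(C)C)[C@@H](O)C=C2C)c(OC)c1 | intermediate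
17 | vanillin | COc1cc(C=O)ccc1O | starting material
18 | pentane-2,4-dione | CC(=O)CC(C)=O | starting material
19 | feruloylacetone (enol form) | COc1cc(/C=C/C(=O)/C=C(/C)O)ccc1O | intermediate
20 | terpecurcumin B | COc1cc(/C=C/C(=O)/C=C(O)/C=C/c2ccc(O[C@H]3C[C@H]([C@@H](C)CCC=C(C)C)[C@@H](O)C=C3C)c(OC)c2)ccc1O | target

**Step count**
Total: 12 steps. Longest linear sequence: 9 steps (steps 1, 2, 3, 6, 7, 8, 9, 10, 12 from (S)-citronellal).

**Steps most likely to fail**

Step 7. The alkylrhodium hydride may undergo β-hydride elimination to enol ethers instead of C–H reductive elimination. CO extrusion may also stall at the hindered quaternary centre, or the silyl enol ether may be lost on heating.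

Step 6. The nitrile or the aryloxy oxygens may tie up the catalyst, formyl-endo or facial selectivity may be insufficient, the enal may react as a heterodiene or stop at the open-chain Mukaiyama–Michael stage, or 11 may polymerise. The fallback sets out from 6 and comes back at 13. A thermal Diels–Alder reaction with 2-ethenyl-4,4,5,5-tetramethyl-1,3,2-dioxaborolane (neat, 110 °C) should give the endo cyclohexenylboronate F1. NaBO3·4H2O in THF–H2O oxidises the C–B bond with retention to the alcohol F2 (hydroxyl cis to the side chain). Mitsunobu etherification with 7 (PPh3, diisopropyl azodicarboxylate) inverts this centre and gives 13. This fallback gives up catalyst control: both ring-face diastereomers form and must be separated at F2.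

Step 8. Zerovalent palladium released in the oxidation may ionise the newly allylic aryl ether, with loss of the phenol and aromatisation, or β-hydride elimination may be slow for the bulky silyl enol ether. The fallback sets out from 13 and comes back at 14. PhSeCl in CH2Cl2 at −78 °C reacts with the silyl enol ether, anti to the ring methyl, to give the α-phenylselanyl ketone F3. H2O2 and pyridine at 0 °C then form the selenoxide, which eliminates syn towards its only β-hydrogen to give 14 without any palladium.

Further compounds
F1 | step 6 | 2-{2-methyl-5-[(2S)-6-methylhept-5-en-2-yl]-4-[(triisopropylsilyl)oxy]cyclohex-3-en-1-yl}-4,4,5,5-tetramethyl-1,3,2-dioxaborolane (boryl, ring methyl and side chain all cis) | CC1(C)OB(OC1(C)C)[C@@H]1C[C@H]([C@@H](C)CCC=C(C)C)C(O[Si](C(C)C)(C(C)C)C(C)C)=C[C@@H]1C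
F2 | step 6 | (1R,2S,5R)-2-methyl-5-[(2S)-6-methylhept-5-en-2-yl]-4-[(triisopropylsilyl)oxy]cyclohex-3-en-1-ol | O[C@@H]1C[C@H]([C@@H](C)CCC=C(C)C)C(O[Si](C(C)C)(C(C)C)C(C)C)=C[C@@H]1C
F3 | step 8 | 4-{[(1S,2R,5R)-2-methyl-5-[(2S)-6-methylhept-5-en-2-yl]-4-oxo-3-(phenylselanyl)cyclohexyl]oxy}-3-methoxybenzonitrile (selenium-bearing centre not assigned) | N#Cc1ccc(O[C@H]2C[C@H]([C@@H](C)CCC=C(C)C)C(=O)C([Se]c3ccccc3)[C@@H]2C)c(OC)c1
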